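The route rests on cutting ring B at C6. This carbon only links C6a, the C3 position of the benzofuran made of rings C and D, to the phenol oxygen O5 of ring A. Raised to a lactone carbonyl, it can be supplied as CO gas. In one operation a chiral palladium hydride puts H on C11a, CO enters at C6a and O5 takes the acyl group. Ring B closes, the furan is dearomatised and both stereocentres appear, C11a under ligand control and C6a by relay to the cis fusion. The precursor is the flat 2-arylbenzofuran 11, whose aryl group is the finished A/E chroman with O5 free and O3 silylated.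

Key step: step 8

Labels: pterocarpan numbering is used (ring A carbons C1–C4, C4a and C11b; then O5, C6, C6a, O11, C11a). Ring A is the trioxygenated benzene, ring B the pyran, ring C the furan, ring D the methoxybenzene and ring E the dimethylpyran.

Remark on ring E: O4 of the prenylated aldehyde is silylated before the acid closure. A free O4 would compete with the chelated O2 and lead to the 6-formyl chroman, which has the wrong ring E orientation.

Remark on the ring fusion: a syn addition of H and acyl to C11a=C6a puts C6 on the face of the new H11a, which is trans to ring A. The cis fusion therefore has to come from the configurational lability of C6a next to the carbonyl group, not from the insertion itself.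

Assumption: the sense of induction of a bisphosphine on a benzofuran cannot be predicted. The route is written with (S)-Xyl-PHANEPHOS. The mirror-image ligand is used if the hydride does not go to the Re face of C11a, which is the face that gives 11aS.

Step 1
Reactants: 1 2,4,6-trihydroxybenzaldehyde; 2 1-bromo-3-methylbut-2-ene
Product: 3 2,4,6-trihydroxy-3-(3-methylbut-2-en-1-yl)benzaldehyde
Conditions: KOH (1 equiv), 2 (0.9 equiv), H2O–MeOH, 0 °C → rt
Reagents that add atoms: 1-bromo-3-methylbut-2-ene (2), CC(C)=CCBr
Why: C-alkylation of a phloroglucinol phenoxide: in the protic medium the hydrogen-bonded oxygens are poor nucleophiles, so the soft allylic bromide is taken by ring carbon C3 (equivalent to C5), and keeping the bromide as the limiting reagent holds back a second prenylation.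

Step 2
Reactants: 3 2,4,6-trihydroxy-3-(3-methylbut-2-en-1-yl)benzaldehyde
Product: 4 2,6-dihydroxy-3-(3-methylbut-2-en-1-yl)-4-(triisopropylsilyloxy)benzaldehyde
Conditions: iPr3SiCl (1.0 equiv), imidazole, DMF, 0 °C
Reagents that add atoms: chlorotriisopropylsilane, CC(C)[Si](Cl)(C(C)C)C(C)C
Why: Site-selective phenol silylation: O4 is the only hydroxyl not ortho to the formyl group, hence the most acidic and the only one free of the intramolecular hydrogen bond, and capping it now leaves O2 as the sole oxygen that flanks the prenyl chain.

Step 3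
Reactants: 4 2,6-dihydroxy-3-(3-methylbut-2-en-1-yl)-4-(triisopropylsilyloxy)benzaldehyde
Product: 5 7-hydroxy-2,2-dimethyl-5-(triisopropylsilyloxy)chroman-8-carbaldehyde
Conditions: Amberlyst 15, toluene, 50 °C
Reagents that add atoms: none
Why: Acid-catalysed intramolecular Markovnikov hydroalkoxylation of an ortho-prenylphenol: protonation gives the tertiary cation, which only O2 can reach, so the chroman oxygen ends beside the formyl-bearing carbon exactly as the C1–O bond of ring E requires, while the aryl silyl ether is inert to the dry resin acid.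

Step 4
Reactants: 5 7-hydroxy-2,2-dimethyl-5-(triisopropylsilyloxy)chroman-8-carbaldehyde
Product: 6 7-(methoxymethoxy)-2,2-dimethyl-5-(triisopropylsilyloxy)chroman-8-carbaldehyde
Conditions: MeOCH2Cl, iPr2NEt, CH2Cl2, 0 → 40 °C
Reagents that add atoms: chloromethyl methyl ether, COCCl
Why: Base-mediated O-alkylation with a chloromethyl ether turns the chelated O5 hydroxyl into an acetal, so that in step 6 only the ring D phenol can attack the alkyne.

Step 5
Reactants: 6 7-(methoxymethoxy)-2,2-dimethyl-5-(triisopropylsilyloxy)chroman-8-carbaldehyde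
Product: 7 8-ethynyl-7-(methoxymethoxy)-2,2-dimethyl-5-(triisopropylsilyloxy)chroman
Conditions: Me3SiCHN2, LiN(iPr)2, THF, −78 °C → rt; H2O
Reagents that add atoms: (trimethylsilyl)diazomethane, C[Si](C)(C)C=[N+]=[N-]
Why: Colvin rearrangement, the silicon version of the Seyferth–Gilbert homologation: addition of the lithiated diazo compound, Peterson-type loss of silanolate, loss of N2 and a 1,2-hydrogen shift give the terminal alkyne under aprotic cold conditions that spare the silyl ether para to the aldehyde, which carbonate in methanol could strip.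

Step 6
Reactants: 7 8-ethynyl-7-(methoxymethoxy)-2,2-dimethyl-5-(triisopropylsilyloxy)chroman; 8 2-iodo-5-methoxyphenol
Product: 10 6-methoxy-2-[7-(methoxymethoxy)-2,2-dimethyl-5-(triisopropylsilyloxy)chroman-8-yl]benzofuran, via diarylalkyne 9 (not isolated)
Conditions: Pd(PPh3)2Cl2 (3 mol %), CuI (5 mol %), Et3N, DMF, rt → 70 °C
Reagents that add atoms: 2-iodo-5-methoxyphenol (8), COc1ccc(I)c(O)c1
Why: Sonogashira coupling followed in the same flask by metal-assisted 5-endo-dig attack of the ring D phenol on the alkyne, a standard heteroannulation of 2-iodophenols, in which the acetal on O5 rules out the isomeric furan on ring A.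

Step 7
Reactants: 10 6-methoxy-2-[7-(methoxymethoxy)-2,2-dimethyl-5-(triisopropylsilyloxy)chroman-8-yl]benzofuran
Product: 11 8-(6-methoxybenzofuran-2-yl)-2,2-dimethyl-5-(triisopropylsilyloxy)chroman-7-ol
Conditions: TsOH·H2O (cat.), MeOH–THF, 45 °C
Reagents that add atoms: none
Why: Acid-catalysed acetal exchange removes the methoxymethyl group, while the aromatic benzofuran, the chroman and the bulky aryl silyl ether are stable to dilute sulfonic acid in methanol.

Step 8
Reactants: 11 8-(6-methoxybenzofuran-2-yl)-2,2-dimethyl-5-(triisopropylsilyloxy)chroman-7-ol; 12 carbon monoxide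
Product: 13 (6aR,11aS)-cis-fused 6-oxo lactone of the O3-triisopropylsilyl target (rings A to E complete, C6 as carbonyl, H6a and H11a cis)
Conditions: Pd(OAc)2 (5 mol %), (S)-Xyl-PHANEPHOS (6 mol %), TsOH·H2O (10 mol %), CO (30 bar), toluene, 60 °C
Reagents that add atoms: carbon monoxide (12), [C-]#[O+]
Why: Proposed new method: the cationic bisphosphine palladium hydride (divalent palladium, formed from Pd(OAc)2, CO, the trace of water and TsOH) should add syn across C11a=C6a, with the enol ether polarisation, the η3-benzyl contact to ring D and the crowding at the fully substituted C11a all sending palladium to C6a and hydride to C11a, after which CO inserts with retention. This leaves the acyl group on the face of the new H11a, trans to ring A and out of reach of O5, so the cis fusion is not delivered by the insertion: the C6a–H of the cationic acylpalladium is benzylic and α to the carbonyl, should exchange through its enol or ketene form, and only the epimer with the acyl cis to ring A can close. Ring B closes by 6-exo-trig addition–elimination of O5 at C6, which returns the palladium hydride and, being irreversible, pays for the lost furan aromaticity. C11a (S) is controlled by the ligand, which selects the Re face for the hydride, and C6a (R in the lactone) is controlled by C11a through the much lower strain of the cis six–five junction. The step needs regioselectivity (palladium on C11a would lead to a spiro five-membered lactone), capture by the intramolecular phenol alone (O3 is silylated and no other nucleophile is present) and a low acid loading and temperature, because O11 is a β-leaving group of the lactone and C11a is benzylic to the electron-rich ring A. The closest known reaction types are the palladium-catalysed asymmetric hydroalkoxycarbonylation of vinylarenes, phenol-terminated carbonylative lactonisation and the dearomative Heck-type carbopalladation of benzofurans that places palladium on C3.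

Step 9
Reactants: 13 (6aR,11aS)-cis-fused 6-oxo lactone
Product: 14 8-[(2S,3S)-3-(hydroxymethyl)-6-methoxy-2,3-dihydrobenzofuran-2-yl]-2,2-dimethyl-5-(triisopropylsilyloxy)chroman-7-ol (cis diol)
Conditions: 13 added to LiAlH4 (excess), THF, −78 → −30 °C; aq. potassium sodium tartrate
Reagents that add atoms: none
Why: Hydride reduction of an aryl lactone: inverse addition to excess LiAlH4 in the cold makes both hydride transfers faster than deprotonation at C6a, so the transient aldehyde neither epimerises nor expels O11 and both stereocentres are carried over unchanged.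

Step 10
Reactants: 14 cis diol
Product: 15 (6aS,11aS)-O3-triisopropylsilyl ether of the target
Conditions: PPh3, DIAD, THF (0.02 M), 0 °C → rt
Reagents that add atoms: none
Why: Mitsunobu etherification: the primary C6 hydroxyl is activated as its oxyphosphonium salt and displaced by the acidic phenol O5 in a 6-exo-tet closure that is possible only because C6 and ring A are cis on ring C, and no stereocentre is involved since C6 is a CH2 group.

Step 11
Reactants: 15 (6aS,11aS)-O3-triisopropylsilyl ether of the target
Product: 16 target, (6aS,11aS)-3-hydroxy-9-methoxypterocarpan with a 2,2-dimethyl-3,4-dihydropyran ring fused through O at C1 and CH2 at C2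
Conditions: Bu4NF, AcOH, THF, 0 °C
Reagents that add atoms: none
Why: Fluoride-induced cleavage of the aryl silyl ether, driven by the Si–F bond and buffered with acetic acid so that the product phenoxide is quenched at once, leaves the ethers and both stereocentres untouched.

Compound list
1 | 2,4,6-trihydroxybenzaldehyde | O=Cc1c(O)cc(O)cc1O | starting material
2 | 1-bromo-3-methylbut-2-ene | CC(C)=CCBr | starting material
3 | 2,4,6-trihydroxy-3-(3-methylbut-2-en-1-yl)benzaldehyde | O=Cc1c(O)cc(O)c(CC=C(C)C)c1O | intermediate
4 | 2,6-dihydroxy-3-(3-methylbut-2-en-1-yl)-4-(triisopropylsilyloxy)benzaldehyde | O=Cc1c(O)cc(O[Si](C(C)C)(C(C)C)C(C)C)c(CC=C(C)C)c1O | intermediate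
5 | 7-hydroxy-2,2-dimethyl-5-(triisopropylsilyloxy)chroman-8-carbaldehyde | O=Cc1c(O)cc(O[Si](C(C)C)(C(C)C)C(C)C)c2CCC(C)(C)Oc12 | intermediate
6 | 7-(methoxymethoxy)-2,2-dimethyl-5-(triisopropylsilyloxy)chroman-8-carbaldehyde | O=Cc1c(OCOC)cc(O[Si](C(C)C)(C(C)C)C(C)C)c2CCC(C)(C)Oc12 | intermediate
7 | 8-ethynyl-7-(methoxymethoxy)-2,2-dimethyl-5-(triisopropylsilyloxy)chroman | C#Cc1c(OCOC)cc(O[Si](C(C)C)(C(C)C)C(C)C)c2CCC(C)(C)Oc12 | intermediate
8 | 2-iodo-5-methoxyphenol | COc1ccc(I)c(O)c1 | starting material
9 | 5-methoxy-2-{[7-(methoxymethoxy)-2,2-dimethyl-5-(triisopropylsilyloxy)chroman-8-yl]ethynyl}phenol (not isolated) | COc1ccc(C#Cc2c(OCOC)cc(O[Si](C(C)C)(C(C)C)C(C)C)c3CCC(C)(C)Oc23)c(O)c1 | intermediate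
10 | 6-methoxy-2-[7-(methoxymethoxy)-2,2-dimethyl-5-(triisopropylsilyloxy)chroman-8-yl]benzofuran | COc1ccc2cc(oc2c1)-c1c(OCOC)cc(O[Si](C(C)C)(C(C)C)C(C)C)c2CCC(C)(C)Oc12 | intermediate
11 | 8-(6-methoxybenzofuran-2-yl)-2,2-dimethyl-5-(triisopropylsilyloxy)chroman-7-ol | COc1ccc2cc(oc2c1)-c1c(O)cc(O[Si](C(C)C)(C(C)C)C(C)C)c2CCC(C)(C)Oc12 | intermediate
12 | carbon monoxide | [C-]#[O+] | starting material
13 | (6aR,11aS)-cis-6-oxo lactone of the O3-triisopropylsilyl target | COc1ccc2c(c1)O[C@@H]1c3c(cc(O[Si](C(C)C)(C(C)C)C(C)C)c4c3OC(C)(C)CC4)OC(=O)[C@H]21 | intermediate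
14 | 8-[(2S,3S)-3-(hydroxymethyl)-6-methoxy-2,3-dihydrobenzofuran-2-yl]-2,2-dimethyl-5-(triisopropylsilyloxy)chroman-7-ol | COc1ccc2c(c1)O[C@H](c3c(O)cc(O[Si](C(C)C)(C(C)C)C(C)C)c4c3OC(C)(C)CC4)[C@@H]2CO | intermediate
15 | (6aS,11aS)-O3-triisopropylsilyl ether of the target | COc1ccc2c(c1)O[C@@H]1c3c(cc(O[Si](C(C)C)(C(C)C)C(C)C)c4c3OC(C)(C)CC4)OC[C@H]21 | intermediate
16 | CNP0207547.1, (6aS,11aS)-3-hydroxy-9-methoxypterocarpan with ring E fused at C1 (O) and C2 (CH2) | COc1ccc2c(c1)O[C@@H]1c3c(cc(O)c4c3OC(C)(C)CC4)OC[C@H]21 | target

Total step count: 11. Longest linear sequence: 11 steps (1 → 16). Compounds 2, 8 and 12 are bought.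

Steps most likely to fail

1. Step 8 (the labelled step). Several things could go wrong.
- The hydride may not add to the aromatic C11a=C6a bond, or may add reversibly without CO uptake.
- Palladium may settle on C11a.
- Facial selectivity may be poor.
- The acyl group may stay trans to ring A and be consumed by intermolecular esterification.
- Acid and heat may trigger β-elimination of O11.

The fallback is known chemistry, an enantioselective carbenoid C–H insertion. It sets out from 6, uses 8 and returns at 14. Aldehyde 6 is reduced (NaBH4, MeOH, 0 °C) to the benzylic alcohol F1. This is joined to iodophenol 8 by Mitsunobu etherification (PPh3, DIAD, THF) to give the aryl benzyl ether F2. Palladium-catalysed coupling of the aryl iodide with ethyl diazoacetate (Pd(PPh3)4, Ag2CO3, Et3N, toluene, rt) gives the aryldiazoacetate F3. Rh2(R-PTTL)4 or its mirror image (toluene, −60 °C) inserts the carbenoid into the benzylic ether C–H bond and should give the cis-2-aryl-2,3-dihydrobenzofuran-3-carboxylate F4 as the (2S,3R) isomer. Acetal exchange (TsOH·H2O, EtOH, 40 °C) frees O5 to give the hydroxy ester F5. LiAlH4 in the cold then reduces F5 to diol 14. Any 13 formed from F5 by lactonisation is reduced to the same diol.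

2. Step 9. Deprotonation at C6a of the lactone or of the transient aldehyde may compete with hydride delivery. The result would be loss of the cis relationship or opening of ring C by expulsion of O11.

The fallback sets out from 13 and returns at 15, bypassing steps 9 and 10. The Lewis-acidic, weakly basic hydride iBu2AlH (1.1 equiv, CH2Cl2, −78 °C) stops at the lactol F6. Ionic reduction (Et3SiH, BF3·OEt2, CH2Cl2, −78 °C) of the derived aryl oxocarbenium ion removes the C6 hydroxyl and gives 15 directly. The more Lewis-basic lactol oxygen is expected to ionise before the aryl ether O11.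

3. Step 2. Silylation may spread over O4 and O6, because the prenyl group crowds O4. Selectivity would be lost, and the regiochemical lock on the chroman closure in step 3 would go with it.

The fallback sets out from 1 and returns at 5, bypassing steps 1 to 3. The unhindered O4 of 1 is silylated first (iPr3SiCl, imidazole, DMF, 0 °C) to give the symmetrical 2,6-dihydroxy-4-silyloxybenzaldehyde F7. Chromene annulation with 3-methylbut-2-enal follows (ethylenediammonium diacetate, toluene, reflux). It proceeds by Knoevenagel-type condensation and then oxa-6π electrocyclisation. By symmetry and with O4 blocked, it can give only the 8-formyl chromene F8. Hydrogenation of the chromene double bond (H2, Pd/C, EtOAc) then gives 5.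

Further compounds
F1 | step 8 | [7-(methoxymethoxy)-2,2-dimethyl-5-(triisopropylsilyloxy)chroman-8-yl]methanol | OCc1c(OCOC)cc(O[Si](C(C)C)(C(C)C)C(C)C)c2CCC(C)(C)Oc12
F2 | step 8 | 8-[(2-iodo-5-methoxyphenoxy)methyl]-7-(methoxymethoxy)-2,2-dimethyl-5-(triisopropylsilyloxy)chroman | COc1ccc(I)c(OCc2c(OCOC)cc(O[Si](C(C)C)(C(C)C)C(C)C)c3CCC(C)(C)Oc23)c1
F3 | step 8 | ethyl 2-diazo-2-(4-methoxy-2-{[7-(methoxymethoxy)-2,2-dimethyl-5-(triisopropylsilyloxy)chroman-8-yl]methoxy}phenyl)acetate | CCOC(=O)C(=[N+]=[N-])c1ccc(OC)cc1OCc1c(OCOC)cc(O[Si](C(C)C)(C(C)C)C(C)C)c2CCC(C)(C)Oc12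
F4 | step 8 | ethyl (2S,3R)-cis-6-methoxy-2-[7-(methoxymethoxy)-2,2-dimethyl-5-(triisopropylsilyloxy)chroman-8-yl]-2,3-dihydrobenzofuran-3-carboxylate | COc1ccc2c(c1)O[C@H](c3c(OCOC)cc(O[Si](C(C)C)(C(C)C)C(C)C)c4c3OC(C)(C)CC4)[C@@H]2C(=O)OCC
F5 | step 8 | ethyl (2S,3R)-cis-2-[7-hydroxy-2,2-dimethyl-5-(triisopropylsilyloxy)chroman-8-yl]-6-methoxy-2,3-dihydrobenzofuran-3-carboxylate | COc1ccc2c(c1)O[C@H](c3c(O)cc(O[Si](C(C)C)(C(C)C)C(C)C)c4c3OC(C)(C)CC4)[C@@H]2C(=O)OCC
F6 | step 9 | (6aR,11aS)-6-hydroxy lactol of the O3-triisopropylsilyl target (both C6 epimers) | COc1ccc2c(c1)O[C@@H]1c3c(cc(O[Si](C(C)C)(C(C)C)C(C)C)c4c3OC(C)(C)CC4)OC(O)[C@H]21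
F7 | step 2 | 2,6-dihydroxy-4-(triisopropylsilyloxy)benzaldehyde | O=Cc1c(O)cc(O[Si](C(C)C)(C(C)C)C(C)C)cc1O
F8 | step 2 | 7-hydroxy-2,2-dimethyl-5-(triisopropylsilyloxy)-2H-chromene-8-carbaldehyde | O=Cc1c(O)cc(O[Si](C(C)C)(C(C)C)C(C)C)c2C=CC(C)(C)Oc12
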